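## Retrosynthetic overview

1. Carotenoid numbering is used: C1–C15 is the hydroxylated half, primed numbers are the cyclohexadiene half. The chain is cut at C11=C12 and C11'=C12' (two Wittig reactions) into C15 salt 14, C10 dialdehyde 19 and C15 salt 18. Each C15 unit is then cut at its ring–alkyne bond C6–C7 (Sonogashira, same enynol 7).
2. In the hydroxylated ring, the fully substituted triad C1(Me2)–C6(alkynyl)=C5(Me) is read as the 2-bromo-3-methyl enone C5(=O)–C6(Br)=C1(Me) of 6. C6–Br takes the alkyne, C1 takes the second methyl (cuprate), and C5 takes its methyl through the enol triflate.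
3. Ring enlargement 5 → 6: C6 is inserted as CBr2 into the enol-ether bond C5=C1 of cyclopentene 4, by carbene addition followed by electrocyclic opening of the bicyclo[3.1.0]hexane.
4. Enabling feature: C6 bears no hydrogen and is flanked in the ring by C5 and C1, which can be the two ends of one enol-ether C=C. The only stereocentre, C3, lies across the ring from C6, two bonds from every bond made or broken. It is therefore bought with (R)-cyclopentenone 1, and both cyclopropane diastereomers converge on one enone.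
5. Ring order: the cyclohexadiene ring is bought as enone 15. The five-membered ring of 1 is enlarged to the six-membered ring in step 4. No other ring is formed.

Key step: step 4

Remark: 1, 7, 15 and 19 are taken as catalogue compounds; all polyene steps are run in the dark under argon.

## Route

Step 1
Reactants: 1 (R)-4-(tert-butyldimethylsilyloxy)cyclopent-2-en-1-one
Product: 2 (R)-4-(tert-butyldimethylsilyloxy)-2-iodocyclopent-2-en-1-one
Conditions: I2, pyridine/CH2Cl2, 0 °C to rt
Reagents that add atoms: iodine, II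
Why: Pyridine-mediated α-iodination of an enone (Baylis–Hillman-type addition, iodination, elimination) should place iodine only at C2 and does not touch the silyloxy-bearing carbon.

Step 2
Reactants: 2 (R)-4-(tert-butyldimethylsilyloxy)-2-iodocyclopent-2-en-1-one
Product: 3 (R)-4-(tert-butyldimethylsilyloxy)-2-methylcyclopent-2-en-1-one
Conditions: MeZnCl, Pd(PPh3)4 (cat.), THF, 0 °C to rt
Reagents that add atoms: methylzinc chloride, C[Zn]Cl
Why: Negishi coupling of an α-iodoenone with an alkylzinc reagent is fast and essentially neutral, so the base-labile 4-silyloxy enone should survive.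

Step 3
Reactants: 3 (R)-4-(tert-butyldimethylsilyloxy)-2-methylcyclopent-2-en-1-one
Product: 4 (S)-tert-butyldimethyl{[3-methyl-4-(triethylsilyloxy)cyclopent-3-en-1-yl]oxy}silane
Conditions: Et3SiH, RhCl(PPh3)3 (cat.), THF, 50 °C
Reagents that add atoms: triethylsilane, CC[SiH](CC)CC
Why: Rh-catalysed 1,4-hydrosilylation of an enone puts H on the β-carbon and Si on oxygen, so the tetrasubstituted enol ether should form as a single regioisomer without any enolate that could expel the silyloxy group (the descriptor changes only by CIP ranking).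

Step 4
Reactants: 4 (S)-tert-butyldimethyl{[3-methyl-4-(triethylsilyloxy)cyclopent-3-en-1-yl]oxy}silane
Product: 6 (S)-2-bromo-5-(tert-butyldimethylsilyloxy)-3-methylcyclohex-2-en-1-one, via dibromocyclopropane adduct 5 (not isolated)
Conditions: CHBr3, KOtBu, pentane, −30 to 0 °C; cold filtration through Celite, solvent change; toluene, 80 °C
Reagents that add atoms: bromoform, BrC(Br)Br
Why: Dibromocarbene, formed by α-elimination from bromoform, adds in a concerted [2+1] cheletropic step to the only C=C of 4, the electron-rich tetrasubstituted enol ether, and so closes the three-membered ring of 5 on either face. On warming, the endo C–Br bond of 5 ionises in concert with disrotatory 2π-electrocyclic opening of the shared C1–C5 bond (Woodward–Hoffmann–DePuy mode), pushed by the bridgehead silyloxy group, so the six-membered ring is not closed by a new bond but arises when the zero bridge of the bicyclo[3.1.0]hexane breaks, and bromide then takes the triethylsilyl group from the oxyallyl cation to release the enone. The closest known reaction type is the dihalocarbene ring expansion of cyclic silyl enol ethers to 2-halocycloalk-2-enones. No lasting stereocentre is made: the two bridgehead centres of 5 become sp2 again, so both diastereomers of 5, each of which carries one endo bromine, should converge on the single enone 6, and C3 is a spectator that keeps the configuration of 1. The step needs cleavage of the internal rather than a peripheral cyclopropane bond and survival of the β-silyloxy ketone; the first is secured by the endo bromide and the bridgehead donor under aprotic conditions, the second by removing the alkoxide base before the opening is driven thermally. In one operation the ring reaches its final size and C6, C1 and C5 receive three different handles (C–Br, enone β-carbon, carbonyl) for the three substituents still missing.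

Step 5
Reactants: 7 (E)-3-methylpent-2-en-4-yn-1-ol
Product: 8 (E)-tert-butyldimethyl[(3-methylpent-2-en-4-yn-1-yl)oxy]silane
Conditions: TBSCl, imidazole, CH2Cl2, 0 °C to rt
Reagents that add atoms: tert-butyldimethylsilyl chloride, CC(C)(C)[Si](C)(C)Cl
Why: Standard silylation of a primary allylic alcohol masks the hydroxyl proton and oxygen against the cuprate and the triflating agent of step 7.

Step 6
Reactants: 6 (S)-2-bromo-5-(tert-butyldimethylsilyloxy)-3-methylcyclohex-2-en-1-one; 8 (E)-tert-butyldimethyl[(3-methylpent-2-en-4-yn-1-yl)oxy]silane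
Product: 9 (S)-5-(tert-butyldimethylsilyloxy)-2-[(E)-5-(tert-butyldimethylsilyloxy)-3-methylpent-3-en-1-yn-1-yl]-3-methylcyclohex-2-en-1-one
Conditions: PdCl2(PPh3)2 (cat.), CuI (cat.), iPr2NH, THF, rt
Reagents that add atoms: none
Why: Sonogashira coupling of an α-haloenone forms the ring–alkyne bond C6–C7 while C1 is still sp2, that is before this bond becomes flanked by a quaternary carbon, and the carbonyl activates C–Br for oxidative addition.

Step 7
Reactants: 9 (S)-5-(tert-butyldimethylsilyloxy)-2-[(E)-5-(tert-butyldimethylsilyloxy)-3-methylpent-3-en-1-yn-1-yl]-3-methylcyclohex-2-en-1-one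
Product: 11 (S)-5-(tert-butyldimethylsilyloxy)-2-[(E)-5-(tert-butyldimethylsilyloxy)-3-methylpent-3-en-1-yn-1-yl]-3,3-dimethylcyclohex-1-en-1-yl trifluoromethanesulfonate, via lithium enolate 10 (not isolated)
Conditions: MeLi/CuI (2:1), Et2O, −20 °C; 9, −40 to 0 °C; then N-(5-chloropyridin-2-yl)bis(trifluoromethanesulfonimide), THF, −78 to 0 °C
Reagents that add atoms: methyllithium (delivered as Me2CuLi), [Li]C; N-(5-chloropyridin-2-yl)bis(trifluoromethanesulfonimide), O=S(=O)(N(c1ccc(Cl)cn1)S(=O)(=O)C(F)(F)F)C(F)(F)F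
Why: Gilman conjugate addition followed by regiospecific O-triflation of the resulting enolate makes C1 a carbon with two identical methyl groups, so no facial selectivity is needed, and the alkyne-conjugated tetrasubstituted enolate has no drive to equilibrate toward C4, from where the silyloxy group could be expelled.

Step 8
Reactants: 11 (S)-5-(tert-butyldimethylsilyloxy)-2-[(E)-5-(tert-butyldimethylsilyloxy)-3-methylpent-3-en-1-yn-1-yl]-3,3-dimethylcyclohex-1-en-1-yl trifluoromethanesulfonate
Product: 12 (R)-tert-butyl({4-[(E)-5-(tert-butyldimethylsilyloxy)-3-methylpent-3-en-1-yn-1-yl]-3,5,5-trimethylcyclohex-3-en-1-yl}oxy)dimethylsilane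
Conditions: MeZnCl, Pd(PPh3)4 (cat.), THF, rt to 40 °C
Reagents that add atoms: methylzinc chloride, C[Zn]Cl
Why: Negishi methylation of an enol triflate whose carbon C5 has an unhindered CH2 neighbour fixes the tetrasubstituted C5=C6 double bond exactly where the enolate was trapped.

Step 9
Reactants: 12 (R)-tert-butyl({4-[(E)-5-(tert-butyldimethylsilyloxy)-3-methylpent-3-en-1-yn-1-yl]-3,5,5-trimethylcyclohex-3-en-1-yl}oxy)dimethylsilane
Product: 13 (R)-4-[(E)-5-hydroxy-3-methylpent-3-en-1-yn-1-yl]-3,5,5-trimethylcyclohex-3-en-1-ol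
Conditions: TBAF, THF, 0 °C to rt
Reagents that add atoms: none
Why: Fluoride cleaves both Si–O bonds without breaking a C–O bond, so C3 keeps its configuration and the enyne is inert.

Step 10
Reactants: 13 (R)-4-[(E)-5-hydroxy-3-methylpent-3-en-1-yn-1-yl]-3,5,5-trimethylcyclohex-3-en-1-ol
Product: 14 {(E)-5-[(R)-4-hydroxy-2,6,6-trimethylcyclohex-1-en-1-yl]-3-methylpent-2-en-4-yn-1-yl}triphenylphosphonium bromide
Conditions: PPh3·HBr, MeOH, rt
Reagents that add atoms: triphenylphosphine hydrobromide, Br.c1ccc(cc1)P(c1ccccc1)c1ccccc1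
Why: Acid-mediated substitution of an allylic alcohol by triphenylphosphine works only where an allyl cation can form, so the primary allylic hydroxyl should react and the secondary homoallylic C3 hydroxyl should stay free.

Step 11
Reactants: 15 2,6,6-trimethylcyclohex-2-en-1-one
Product: 16 2,6,6-trimethylcyclohexa-1,3-dien-1-yl trifluoromethanesulfonate
Conditions: Tf2O, 2,6-di-tert-butyl-4-methylpyridine, CH2Cl2, 0 °C to rt
Reagents that add atoms: trifluoromethanesulfonic anhydride, O=S(=O)(OS(=O)(=O)C(F)(F)F)C(F)(F)F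
Why: O-Triflation of an enone followed by loss of a γ-proton gives the conjugated dienyl triflate, and here only the ring CH2 at C4 can lose that proton because the α'-carbon is quaternary.

Step 12
Reactants: 16 2,6,6-trimethylcyclohexa-1,3-dien-1-yl trifluoromethanesulfonate; 7 (E)-3-methylpent-2-en-4-yn-1-ol
Product: 17 (E)-3-methyl-5-(2,6,6-trimethylcyclohexa-1,3-dien-1-yl)pent-2-en-4-yn-1-ol
Conditions: Pd(PPh3)4 (cat.), CuI (cat.), Et3N, DMF, 50 °C
Reagents that add atoms: none
Why: Sonogashira coupling of a vinyl triflate tolerates the free alcohol, and the rod-shaped copper acetylide is the least demanding partner for a carbon flanked by CMe2 and C–Me.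

Step 13
Reactants: 17 (E)-3-methyl-5-(2,6,6-trimethylcyclohexa-1,3-dien-1-yl)pent-2-en-4-yn-1-ol
Product: 18 [(E)-3-methyl-5-(2,6,6-trimethylcyclohexa-1,3-dien-1-yl)pent-2-en-4-yn-1-yl]triphenylphosphonium bromide
Conditions: PPh3·HBr, MeOH, rt
Reagents that add atoms: triphenylphosphine hydrobromide, Br.c1ccc(cc1)P(c1ccccc1)c1ccccc1
Why: This is the same allylic alcohol to phosphonium salt conversion as in step 10, and the buffered acid is too weak to disturb the gem-dimethyl-blocked cyclohexadiene.

Step 14
Reactants: 18 [(E)-3-methyl-5-(2,6,6-trimethylcyclohexa-1,3-dien-1-yl)pent-2-en-4-yn-1-yl]triphenylphosphonium bromide; 19 (2E,4E,6E)-2,7-dimethylocta-2,4,6-trienedial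
Product: 21 (2E,4E,6E,8E,10E)-2,7,11-trimethyl-13-(2,6,6-trimethylcyclohexa-1,3-dien-1-yl)trideca-2,4,6,8,10-pentaen-12-ynal, via phosphorus ylide 20 (not isolated)
Conditions: NaOMe, MeOH/CH2Cl2, 0 °C to rt, slow addition to excess 19; then EtOH, 70 °C
Reagents that add atoms: none
Why: Wittig olefination (C15 + C10) with the dialdehyde in excess should stop at the monoadduct, and any sterically hindered Z isomer at the new C11'=C12' bond should relax thermally to E.

Step 15
Reactants: 14 {(E)-5-[(R)-4-hydroxy-2,6,6-trimethylcyclohex-1-en-1-yl]-3-methylpent-2-en-4-yn-1-yl}triphenylphosphonium bromide; 21 (2E,4E,6E,8E,10E)-2,7,11-trimethyl-13-(2,6,6-trimethylcyclohexa-1,3-dien-1-yl)trideca-2,4,6,8,10-pentaen-12-ynal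
Product: 23 (3R)-all-E-3',4',7,8,7',8'-hexadehydro-β,β-caroten-3-ol, via phosphorus ylide 22 (not isolated)
Conditions: NaOMe, MeOH/CH2Cl2, 0 °C to rt; then EtOH, 70 °C, crystallisation
Reagents that add atoms: none
Why: Wittig olefination (C15 + C25) forms C11=C12 with the C3 hydroxyl unprotected, the hindered 11Z isomer (C10–H against C13–Me) should isomerise on gentle heating, and the all-E polyene should be the form that crystallises.

## Compound list

1 | (R)-4-(tert-butyldimethylsilyloxy)cyclopent-2-en-1-one | O=C1C=C[C@H](O[Si](C)(C)C(C)(C)C)C1 | starting material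
2 | (R)-4-(tert-butyldimethylsilyloxy)-2-iodocyclopent-2-en-1-one | O=C1C(I)=C[C@H](O[Si](C)(C)C(C)(C)C)C1 | intermediate
3 | (R)-4-(tert-butyldimethylsilyloxy)-2-methylcyclopent-2-en-1-one | O=C1C(C)=C[C@H](O[Si](C)(C)C(C)(C)C)C1 | intermediate
4 | (S)-tert-butyldimethyl{[3-methyl-4-(triethylsilyloxy)cyclopent-3-en-1-yl]oxy}silane | CC[Si](CC)(CC)OC1=C(C)C[C@H](O[Si](C)(C)C(C)(C)C)C1 | intermediate
5 | (3S)-6,6-dibromo-3-(tert-butyldimethylsilyloxy)-5-methyl-1-(triethylsilyloxy)bicyclo[3.1.0]hexane, both cyclopropane-face diastereomers | CC[Si](CC)(CC)OC12C[C@@H](O[Si](C)(C)C(C)(C)C)CC1(C)C2(Br)Br | intermediate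
6 | (S)-2-bromo-5-(tert-butyldimethylsilyloxy)-3-methylcyclohex-2-en-1-one | O=C1C(Br)=C(C)C[C@H](O[Si](C)(C)C(C)(C)C)C1 | intermediate
7 | (E)-3-methylpent-2-en-4-yn-1-ol | C#C/C(C)=C/CO | starting material
8 | (E)-tert-butyldimethyl[(3-methylpent-2-en-4-yn-1-yl)oxy]silane | C#C/C(C)=C/CO[Si](C)(C)C(C)(C)C | intermediate
9 | (S)-5-(tert-butyldimethylsilyloxy)-2-[(E)-5-(tert-butyldimethylsilyloxy)-3-methylpent-3-en-1-yn-1-yl]-3-methylcyclohex-2-en-1-one | O=C1C(C#C/C(C)=C/CO[Si](C)(C)C(C)(C)C)=C(C)C[C@H](O[Si](C)(C)C(C)(C)C)C1 | intermediate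
10 | lithium (S)-enolate of the 3,3-dimethyl ketone formed from 9 (O–Li on C5, C5=C6) | [Li]OC1=C(C#C/C(C)=C/CO[Si](C)(C)C(C)(C)C)C(C)(C)C[C@H](O[Si](C)(C)C(C)(C)C)C1 | intermediate
11 | (S)-5-(tert-butyldimethylsilyloxy)-2-[(E)-5-(tert-butyldimethylsilyloxy)-3-methylpent-3-en-1-yn-1-yl]-3,3-dimethylcyclohex-1-en-1-yl trifluoromethanesulfonate | O=S(=O)(OC1=C(C#C/C(C)=C/CO[Si](C)(C)C(C)(C)C)C(C)(C)C[C@H](O[Si](C)(C)C(C)(C)C)C1)C(F)(F)F | intermediate
12 | (R)-tert-butyl({4-[(E)-5-(tert-butyldimethylsilyloxy)-3-methylpent-3-en-1-yn-1-yl]-3,5,5-trimethylcyclohex-3-en-1-yl}oxy)dimethylsilane | CC1=C(C#C/C(C)=C/CO[Si](C)(C)C(C)(C)C)C(C)(C)C[C@H](O[Si](C)(C)C(C)(C)C)C1 | intermediate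
13 | (R)-4-[(E)-5-hydroxy-3-methylpent-3-en-1-yn-1-yl]-3,5,5-trimethylcyclohex-3-en-1-ol | CC1=C(C#C/C(C)=C/CO)C(C)(C)C[C@H](O)C1 | intermediate
14 | {(E)-5-[(R)-4-hydroxy-2,6,6-trimethylcyclohex-1-en-1-yl]-3-methylpent-2-en-4-yn-1-yl}triphenylphosphonium bromide | CC1=C(C#C/C(C)=C/C[P+](c2ccccc2)(c2ccccc2)c2ccccc2)C(C)(C)C[C@H](O)C1.[Br-] | intermediate
15 | 2,6,6-trimethylcyclohex-2-en-1-one | CC1=CCCC(C)(C)C1=O | starting material
16 | 2,6,6-trimethylcyclohexa-1,3-dien-1-yl trifluoromethanesulfonate | CC1=C(OS(=O)(=O)C(F)(F)F)C(C)(C)CC=C1 | intermediate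
17 | (E)-3-methyl-5-(2,6,6-trimethylcyclohexa-1,3-dien-1-yl)pent-2-en-4-yn-1-ol | CC1=C(C#C/C(C)=C/CO)C(C)(C)CC=C1 | intermediate
18 | [(E)-3-methyl-5-(2,6,6-trimethylcyclohexa-1,3-dien-1-yl)pent-2-en-4-yn-1-yl]triphenylphosphonium bromide | CC1=C(C#C/C(C)=C/C[P+](c2ccccc2)(c2ccccc2)c2ccccc2)C(C)(C)CC=C1.[Br-] | intermediate
19 | (2E,4E,6E)-2,7-dimethylocta-2,4,6-trienedial | O=C/C(C)=C/C=C/C=C(C)/C=O | starting material
20 | ylide of 18 | CC1=C(C#C/C(C)=C/[CH-][P+](c2ccccc2)(c2ccccc2)c2ccccc2)C(C)(C)CC=C1 | intermediate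
21 | (2E,4E,6E,8E,10E)-2,7,11-trimethyl-13-(2,6,6-trimethylcyclohexa-1,3-dien-1-yl)trideca-2,4,6,8,10-pentaen-12-ynal | CC1=C(C#C/C(C)=C/C=C/C(C)=C/C=C/C=C(C)/C=O)C(C)(C)CC=C1 | intermediate
22 | ylide of 14 | CC1=C(C#C/C(C)=C/[CH-][P+](c2ccccc2)(c2ccccc2)c2ccccc2)C(C)(C)C[C@H](O)C1 | intermediate
23 | (3R)-all-E-3',4',7,8,7',8'-hexadehydro-β,β-caroten-3-ol | CC1=C(C#C/C(C)=C/C=C/C(C)=C/C=C/C=C(C)/C=C/C=C(\C)C#CC2=C(C)C[C@@H](O)CC2(C)C)C(C)(C)CC=C1 | target

## Step count and risks

Total step count: 15. Longest linear sequence: 10 (steps 1, 2, 3, 4, 6, 7, 8, 9, 10, 15).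

**Step 7.** Methyl transfer to the fully substituted β-carbon C1 may be slow. Then 1,2-addition, enolate equilibration toward C4, loss of silanolate and aromatisation could overtake the conjugate addition.

The fallback sets out from 4 and comes back at 12. It makes the quaternary carbon on the five-membered ring and enlarges the ring afterwards.
- The enol Si–O bond of 4 is cleaved with MeLi (THF/DMPU) to the lithium enolate F1.
- F1 is C-methylated with MeI to (S)-4-(tert-butyldimethylsilyloxy)-2,2-dimethylcyclopentan-1-one F2.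
- Lewis-acid-promoted diazoalkane homologation (diazoethane, BF3·OEt2, −78 °C) follows, in which the CH2 group migrates in preference to the quaternary carbon. It enlarges the ring to (4R)-4-(tert-butyldimethylsilyloxy)-2,2,6-trimethylcyclohexan-1-one F3. The configuration at the methyl-bearing carbon of F3 is irrelevant.
- The lithium acetylide F4, made from 8 and n-BuLi, adds to F3 to give the tertiary propargylic alcohol F5.
- Dehydration (POCl3, pyridine) is possible only toward the methyl-bearing carbon and gives 12.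

**Step 4.** The cyclopropane may open while alkoxide is still present, so that the new β-silyloxy enone loses its silyloxy group by E1cB. Alternatively, protolytic cleavage of a peripheral cyclopropane bond may keep the five-membered ring.

The fallback sets out from 4 and comes back at 6. It replaces the cationic opening by a radical one.
- Simmons–Smith cyclopropanation (Et2Zn, CH2I2) gives the siloxycyclopropane F6.
- FeCl3 in DMF oxidises F6 with cleavage of the internal bond, through the tertiary radical at the methyl-bearing carbon, to the ring-enlarged β-chloro ketone F7.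
- NaOAc in MeOH eliminates HCl to give (S)-5-(tert-butyldimethylsilyloxy)-3-methylcyclohex-2-en-1-one F8.
- Br2 in CH2Cl2 gives the dibromide F9, and Et3N removes HBr to give 6.

**Step 12.** Oxidative addition and transmetalation at the triflate-bearing carbon, flanked by CMe2 and C–Me, may be slow. Alkyne homocoupling and triflate hydrolysis could then overtake the coupling.

The fallback sets out from 15 and 8 and comes back at 17. It forms the hindered bond by carbonyl addition.
- 8 is converted with EtMgBr into the bromomagnesium acetylide F10.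
- F10 adds 1,2 to 15 to give the tertiary allylic-propargylic alcohol F11.
- Acid-catalysed 1,4-dehydration (pTsOH cat., toluene, molecular sieves) ionises this doubly activated alcohol and removes a proton from the ring CH2 next to the allyl terminus. This gives the dienyne silyl ether F12.
- TBAF converts F12 into 17.

## Further compounds

F1 | step 7 | lithium (S)-4-(tert-butyldimethylsilyloxy)-2-methylcyclopent-1-en-1-olate | [Li]OC1=C(C)C[C@H](O[Si](C)(C)C(C)(C)C)C1
F2 | step 7 | (S)-4-(tert-butyldimethylsilyloxy)-2,2-dimethylcyclopentan-1-one | O=C1C(C)(C)C[C@H](O[Si](C)(C)C(C)(C)C)C1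
F3 | step 7 | (4R)-4-(tert-butyldimethylsilyloxy)-2,2,6-trimethylcyclohexan-1-one, C6 epimers | O=C1C(C)(C)C[C@H](O[Si](C)(C)C(C)(C)C)CC1C
F4 | step 7 | lithium acetylide of 8 | [Li]C#C/C(C)=C/CO[Si](C)(C)C(C)(C)C
F5 | step 7 | (4R)-4-(tert-butyldimethylsilyloxy)-1-[(E)-5-(tert-butyldimethylsilyloxy)-3-methylpent-3-en-1-yn-1-yl]-2,2,6-trimethylcyclohexan-1-ol, isomers at C1 and C6 | OC1(C#C/C(C)=C/CO[Si](C)(C)C(C)(C)C)C(C)(C)C[C@H](O[Si](C)(C)C(C)(C)C)CC1C
F6 | step 4 | (3S)-3-(tert-butyldimethylsilyloxy)-5-methyl-1-(triethylsilyloxy)bicyclo[3.1.0]hexane, both cyclopropane-face diastereomers | CC[Si](CC)(CC)OC12C[C@@H](O[Si](C)(C)C(C)(C)C)CC1(C)C2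
F7 | step 4 | (5R)-5-(tert-butyldimethylsilyloxy)-3-chloro-3-methylcyclohexan-1-one, C3 epimers | O=C1CC(C)(Cl)C[C@H](O[Si](C)(C)C(C)(C)C)C1
F8 | step 4 | (S)-5-(tert-butyldimethylsilyloxy)-3-methylcyclohex-2-en-1-one | O=C1C=C(C)C[C@H](O[Si](C)(C)C(C)(C)C)C1
F9 | step 4 | (5R)-2,3-dibromo-5-(tert-butyldimethylsilyloxy)-3-methylcyclohexan-1-one, isomers at C2 and C3 | O=C1C(Br)C(C)(Br)C[C@H](O[Si](C)(C)C(C)(C)C)C1
F10 | step 12 | bromomagnesium acetylide of 8 | Br[Mg]C#C/C(C)=C/CO[Si](C)(C)C(C)(C)C
F11 | step 12 | 1-[(E)-5-(tert-butyldimethylsilyloxy)-3-methylpent-3-en-1-yn-1-yl]-2,6,6-trimethylcyclohex-2-en-1-ol, racemic | CC1=CCCC(C)(C)C1(O)C#C/C(C)=C/CO[Si](C)(C)C(C)(C)C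
F12 | step 12 | (E)-tert-butyldimethyl{[3-methyl-5-(2,6,6-trimethylcyclohexa-1,3-dien-1-yl)pent-2-en-4-yn-1-yl]oxy}silane | CC1=C(C#C/C(C)=C/CO[Si](C)(C)C(C)(C)C)C(C)(C)CC=C1
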